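The readings are calculated on assumed constants.

If the part of the electrophile that has reacted by 10 min, X, is taken as a large term given by an earlier run plus a small correction for free base, the correction is what remains to compute.

in all of them: electrophile 28 mM

| flask | nucleophile | free base | remark | time |
|---|---|---|---|---|
| noon | 56 mM | 52 mM | run made earlier |  |
| winter | 56 mM | 280 mM | run made earlier |  |
| cedar | 56.0 mM | 84.0 mM |  | 10 min |
| maple | 56.0 mM | 170 mM |  | 10 min |
| oak | 56.0 mM | 340 mM |  | 10 min |

| run | time / min | electrophile / % | target / % |
|---|---|---|---|
| noon | 2.00 | 42.5 | 53.0 |
| noon | 4.00 | 27.5 | 62.8 |
| noon | 6.00 | 21.1 | 62.4 |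
| noon | 8.00 | 16.7 | 60.6 |
| noon | 10.0 | 14.7 | 56.7 |
| winter | 2.00 | 42.6 | 39.9 |
| winter | 4.00 | 26.9 | 32.6 |
| winter | 6.00 | 20.6 | 23.3 |
| winter | 8.00 | 15.0 | 16.9 |
| winter | 10.0 | 11.4 | 12.1 |

(scatter of a reading: 0.5 percentage points)

- part of the electrophile that has reacted at the end, cedar
- part of the electrophile that has reacted at the end, maple
- part of the electrophile that has reacted at the end, oak
- what raising the concentration of free base from its lowest to its highest value here does to the part of the electrophile that has reacted (changes below 5 percentage points count as none) (it falls / it rises / no change)



Read column against column, the electrophile of the noon and winter runs stands at 42.5% and 42.6% after 2.00 min, and at 21.1% and 20.6% after 6.00 min, although the winter run holds 5.38 times the free base of the noon run, so up to that time the loss of electrophile reads as close to zero order in free base. The target column parts widely, 56.7% against 12.1% in the last row, but X is read from the electrophile column. That last row gives X as 85.3% for noon and 88.6% for winter, a gap of 3.3 percentage points, larger than the 0.71 points by which a difference of two readings scatters. Taking X as straight in the logarithm of free base, this gap gives s = 2 points, the base increment, meaning the gain in X per e-fold of free base at that time.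

Added to the noon value, s gives 86.2% for cedar, 87.6% for maple and 89.0% for oak. The reckoned rise from cedar to oak is thus 2.7 points, less than the 5 points that count as a change.

The forecast says 86.8%, 88% and 88.9%, with no change as its trend, on the ground that “The gap should saturate once base is in clear excess.” Its cedar figure stands above the one reckoned here, and both give the same trend.

The flasks give 85.9%, 86.7% and 87.7%, so the verdict is no change.

    electrophile + nucleophile ⇌ acid set free + target (K = 0.170, k = 0.200 /M/s)
    nucleophile + acid set free ⇌ protonated nucleophile, settled at all times (K = 18000 /M)
    acid set free + free base ⇌ salt of the base, settled at all times (K = 37.0 /M)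
    free base + target → over-reaction product (k = 0.0180 /M/s)

The rise from cedar to oak is 1.8 points, smaller than the 2.7 points reckoned with s. In a neighbouring flask, maple with 68 mM of free base, s gives 85.8%, and that flask reaches 85.7%. Its electrophile is 14.3% at 10.0 min, close to the 13.3% in maple, yet its target stands at 50.4% against 24.0% in maple.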